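## The problem

Atom labels used throughout: C1 is the carboxyl carbon; C2=C3 the cage alkene (C2 bears C1); C4 the bridgehead carbinol; C5 a methylene; C6 a methine; C7 the gem-dimethyl ether carbon; C8 the prenylated ether carbon; C9 the cage ketone; C10 the bridgehead ether carbon. Ring A carbons are C1′ (CH–prenyl), C2′ (C=O), C3′=C4′ (pyran-fused alkene), C5′ (C=O) and C6′ (spiro carbon).

Compound 31 joins two halves through a spiro acylal: C6′ of ring A carries both the acyl oxygen of C1 and the ether oxygen of C10, which closes a 1,3-dioxan-4-one. The cage is a bicyclo[2.2.2]oct-2-ene (bridgeheads C4 and C10; bridges C2=C3, C5–C6 and C9–C8) in which C6 and C8 are tied by C7Me2–O into a tetrahydrofuran. There are six stereocentres. Once the cage exists C4 is fixed by the bridge, so the real tasks are the absolute configuration at C8, the relation of C6 to C8 (1,3 across the ring carbon C10) and the cis ring fusion C6/C10. The two ring A centres come last; C1′ is epimerisable. Two prenyl groups and the chromene alkene exclude ozone, peracids, dioxiranes, singlet oxygen and hydrogenation. A free C10 alkoxide is β to a C9 carbonyl and invites retro-aldol cleavage, C4–OH/C9=O is an α-ketol, and the acylal will not tolerate base or nucleophiles. The enabling feature is the C4–C9 bond: both carbons are at the carbonyl oxidation level, so an aldehyde at C9 and a ring ketone at C4, held 1,4 across a cis-fused tetrahydrofuran–cyclohexenone, can be joined by acyl-anion umpolung, and that one bond closes the bicyclo[2.2.2]octenone.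

## Retrosynthesis

**Acylal.** In 31 the C10–O–C6′ bond is cut first, giving the acyloxyquinone 29 (silyl ether) and its free alcohol 30. Cutting the ester first would leave a hindered tertiary alkoxide to attack a quinone intermolecularly. In the chosen order the alcohol is delivered through a six-membered transition state. The precursor loses the spiro centre and C1′. The forward step asks the C10 hydroxyl to add to the acyloxy-bearing quinone carbon and the enol to ketonise at C1′.

**Ester.** 29 is cut at the ester C–O bond into cage acid 22 and hydroxyquinone 27. This is the convergent joint. 27 is traced to 26 (C-prenylation with 6), 26 to chromenediol 25 (phenol-to-quinone oxidation para to the C5 hydroxyl), and 25 to phloroglucinol 23 and 3-methylbut-2-enal 24.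

**Ester protecting group.** 22 comes from the tert-butyl ester 20. A tert-butyl ester is chosen over an ethyl ester because it survives the hydride steps below and is removed without hydroxide, which the α-ketol and β-silyloxy ketone would not tolerate.

**Key cut.** 20 is cut at C4–C9 to keto aldehyde 19. Aldol-type cuts at C4–C5 or C3–C4 have no matching donor, and a Diels–Alder cut of the bicyclooctene would need a diene carrying the quaternary C10 and C8. The C4–C9 cut is the only one that uses the α-ketol as such. It removes one ring and one stereocentre and leaves a bicycle. The forward step needs 1,2-addition of an acyl anion equivalent to the enone carbonyl.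

**Redox adjustment.** 19 comes from diol 18 by double oxidation, 18 from allylic alcohol 17 (methyl ester reduction), 17 from enone 16 (1,2-reduction) and 16 from tertiary alcohol 15 (silylation). The C9 ester is kept as an ester until all cage stereocentres except C4 are set, because it is the small, chelating group that the earlier selectivity relies on.

**C10–O bond.** 15 is cut at C10–O to the bicyclic keto diester 13 (C10=C2 alkene). The more obvious cut, C10–C2 by intermolecular addition of a two-carbon acyl-anion equivalent to a furanone ketone, was set aside. The nucleophile would have to enter cis to the C6 side chain, against the normal preference, and the usual way of turning a diazo adduct into a keto ester uses oxidants that attack prenyl groups. With C10 sp2, oxygen can only be returned on the face that gives the cis-fused bicycle.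

**Ring closure.** 13 is cut at C10=C2 (Horner–Wadsworth–Emmons) and C2–C3 (alkylation) into bromo ketone 10 and phosphonoacetate 11. Because the closure is intramolecular the ring fusion cannot be wrong, and the C4 ketone never coexists with a strong base and a free methyl ketone.

**Side chain.** 10 comes from enol ether 9 (bromination and hydrolysis), and 9 from furanone 7 and 3-bromo-2-methoxyprop-1-ene 8 by enolate alkylation at C6. This step must place the chain trans to the prenyl group.

**Furanone.** 7 is cut at C8–CH2 to keto ester 5 and prenyl bromide 6; a chiral phase-transfer catalyst sets C8. 5 is cut at O–C8 (carbenoid O–H insertion) to diazo ester 4, which comes from 3, and 3 from methyl acetoacetate 1 and acetone 2. A one-step oxa-Michael/Dieckmann union of a glycolate with a 3-methylbut-2-enoate is shorter, but it can close in two senses and is expected to put the ester next to the gem-dimethyl carbon; the insertion route cannot.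

## Roads not taken

**Alternative 1:** The quaternary ether carbon C8 is cut at both C8–O and C8–CH2(prenyl). Forward, Rh2(OAc)4 decomposes the 2-diazo-1,3-dione A2; the carbenoid is trapped by the 1,1-dimethylallyl ether oxygen and the oxonium ylide undergoes a [2,3] shift to the bridged ether dione A1 (6-oxabicyclo[3.2.1]octane-4,8-dione). Merits: the tetrahydrofuran, the quaternary centre and the prenyl group arrive in one step, and the C9–C4 bond is already present. Weak points: A2 needs a di-tertiary ether, which is hard to make and a poor ylide donor; a [1,2] shift and C–H insertion compete; enantiocontrol rests on the single C6 centre or on a chiral catalyst. A1 also still lacks C1–C3 and the C4 hydroxyl, so a second ring has to be built across a hindered dione. On connectivity at C8 this road is more secure than the chosen plan, which relies on an ion-pair alkylation. Against that the chosen plan carries C1–C3 and the C4 oxygen into the cage-closing step, so the cage is complete when it forms.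

**Alternative 2:** Ring A is cut at C6′–C1′. Forward, the bis-enolate of the acetal diketone A4 (acetal C–H and the CH2 beside the other ketone) is oxidised by divalent copper, as Cu(2-ethylhexanoate)2, to the silyl ether A3 of the target. Merits: the acylal is made early by ordinary acetalisation, and the spiro centre and C1′ form under kinetic control. Weak points: an anion at the acetal carbon sits β to an acyloxy leaving group and can open the dioxanone; two strong-base enolisations must be carried out beside the cage ketone and two esters; a quaternary spiro carbon has to form by radical coupling next to a hindered centre. This road could give better control of the spiro configuration than the chosen thermodynamic closure. It does nothing for the cage, which must be made in any case, and the chosen plan uses only mild acid in its last step.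

**Alternative 3:** The cage is cut at C6–C10 and O–C7. Forward, Me2AlCl activates the C10 ketone of the dearomatised diprenyl benzoate A6, the prenyl group on C4 attacks through its alkene CH, and the tertiary cation is trapped by the C8 hydroxyl to give cage diol A5. Merits: two rings and two bonds in one step from a precursor a few steps from a benzoate; it is much the shortest road. Weak points: A6 has two tertiary carbinols whose relative and absolute configuration must be set during dearomatisation; two prenyl groups and two ketones allow four pairings; α-ketol shifts and proton loss from the cation compete under Lewis acid. If it worked it would beat the chosen plan on step count by a wide margin. What the chosen plan offers in exchange is that every stereocentre has an identified control element and every ring-forming step has one reasonable outcome.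

Key step: step 13

Assumptions: 8 and 11 are taken as purchasable. Step 4 is written for the catalyst pseudoenantiomer that gives the (R)-ester. The acylal of 31 is taken to form reversibly, so that C6′ and C1′ end in the more stable arrangement, which is assumed to be the natural one.

## Route

Step 1
Reactants: 1 methyl acetoacetate; 2 acetone
Product: 3 methyl 5-hydroxy-5-methyl-3-oxohexanoate
Conditions: NaH, THF, 0 °C; n-BuLi, −10 °C; 2, −78 → 0 °C; NH4Cl (aq)
Reagents that add atoms: none
Why: Dianion aldol addition; the terminal carbanion of the β-keto ester dianion is the more nucleophilic site and adds to the ketone, giving the tertiary alcohol.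

Step 2
Reactants: 3 methyl 5-hydroxy-5-methyl-3-oxohexanoate
Product: 4 methyl 2-diazo-5-hydroxy-5-methyl-3-oxohexanoate
Conditions: 4-acetamidobenzenesulfonyl azide, Et3N, MeCN, 0 °C → rt
Reagents that add atoms: 4-acetamidobenzenesulfonyl azide, CC(=O)Nc1ccc(cc1)S(=O)(=O)N=[N+]=[N-]
Why: Regitz diazo transfer to the active methylene of a β-keto ester; the tertiary alcohol is inert.

Step 3
Reactants: 4 methyl 2-diazo-5-hydroxy-5-methyl-3-oxohexanoate
Product: 5 methyl 5,5-dimethyl-3-oxotetrahydrofuran-2-carboxylate (racemic)
Conditions: Rh2(OAc)4 (1 mol%), CH2Cl2, reflux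
Reagents that add atoms: none
Why: Intramolecular rhodium-carbenoid O–H insertion closes the five-membered ether, a standard route to 3-oxotetrahydrofuran-2-carboxylates, and puts the ester on the carbon next to oxygen without ambiguity.

Step 4
Reactants: 5 methyl 5,5-dimethyl-3-oxotetrahydrofuran-2-carboxylate; 6 prenyl bromide (1-bromo-3-methylbut-2-ene)
Product: 7 methyl (2R)-5,5-dimethyl-2-(3-methylbut-2-en-1-yl)-3-oxotetrahydrofuran-2-carboxylate
Conditions: N-(9-anthracenylmethyl)cinchonidinium or N-(9-anthracenylmethyl)cinchoninium bromide (10 mol%, pseudoenantiomer giving 2R), K2CO3 (solid), toluene, −20 °C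
Reagents that add atoms: none
Why: Asymmetric phase-transfer C-alkylation of a cyclic β-keto ester; the enolate–ammonium ion pair exposes one face to the allylic bromide and sets C8, which is quaternary and cannot racemise.

Step 5
Reactants: 7 methyl (2R)-5,5-dimethyl-2-(3-methylbut-2-en-1-yl)-3-oxotetrahydrofuran-2-carboxylate; 8 3-bromo-2-methoxyprop-1-ene
Product: 9 methyl (2R,4S)-4-(2-methoxyprop-2-en-1-yl)-5,5-dimethyl-2-(3-methylbut-2-en-1-yl)-3-oxotetrahydrofuran-2-carboxylate (side chain cis to the ester, trans to prenyl)
Conditions: LiN(iPr)2, THF, −78 °C; 8, DMPU, −78 → −30 °C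
Reagents that add atoms: none
Why: Kinetic enolate alkylation; the enolate can form only toward C6, and lithium chelation between the enolate oxygen and the ester carbonyl holds the ester over the oxygen end while the prenyl chain covers the other face, so the allylic bromide should enter anti to prenyl (1,3-induction).

Step 6
Reactants: 9 methyl (2R,4S)-4-(2-methoxyprop-2-en-1-yl)-5,5-dimethyl-2-(3-methylbut-2-en-1-yl)-3-oxotetrahydrofuran-2-carboxylate
Product: 10 methyl (2R,4S)-4-(3-bromo-2-oxopropyl)-5,5-dimethyl-2-(3-methylbut-2-en-1-yl)-3-oxotetrahydrofuran-2-carboxylate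
Conditions: NBS (1.05 equiv), THF/H2O 4:1, 0 °C
Reagents that add atoms: N-bromosuccinimide, O=C1CCC(=O)N1Br; water, O
Why: Bromination of an enol ether with hydrolysis of the oxocarbenium ion gives the bromomethyl ketone; the enol ether is far more nucleophilic than the trisubstituted prenyl alkene, and the neutral medium leaves C6 untouched.

Step 7
Reactants: 10 methyl (2R,4S)-4-(3-bromo-2-oxopropyl)-5,5-dimethyl-2-(3-methylbut-2-en-1-yl)-3-oxotetrahydrofuran-2-carboxylate; 11 tert-butyl 2-(diethoxyphosphoryl)acetate
Product: 13 7-tert-butyl 1-methyl 3,3-dimethyl-1-(3-methylbut-2-en-1-yl)-5-oxo-1,3,3a,4,5,6-hexahydro-2-benzofuran-1,7-dicarboxylate (C7=C7a alkene; H-3a on the prenyl face), via keto phosphonate 12 (not isolated)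
Conditions: 11, NaH (1.05 equiv), THF, 0 °C; 10, 0 °C → rt; NaH (1.1 equiv), 0 → 65 °C
Reagents that add atoms: none
Why: SN2 alkylation of the soft phosphonoacetate anion at the α-bromo ketone, then intramolecular Horner–Wadsworth–Emmons olefination of the ring ketone closes the six-membered ring; C10 becomes sp2, so no stereocentre is formed and the C6 centre is kept.

Step 8
Reactants: 13 7-tert-butyl 1-methyl 3,3-dimethyl-1-(3-methylbut-2-en-1-yl)-5-oxo-1,3,3a,4,5,6-hexahydro-2-benzofuran-1,7-dicarboxylate
Product: 15 7-tert-butyl 1-methyl 7a-hydroxy-3,3-dimethyl-1-(3-methylbut-2-en-1-yl)-5-oxo-1,3,3a,4,5,7a-hexahydro-2-benzofuran-1,7-dicarboxylate (cis-fused; 7a-OH cis to H-3a and to prenyl), via tertiary hydroperoxide 14 (not isolated)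
Conditions: Cs2CO3 (20 mol%), P(OEt)3 (2 equiv), O2 (1 atm), DMSO, rt
Reagents that add atoms: dioxygen, O=O
Why: Base-mediated aerobic γ-oxygenation of the extended enolate of a β,γ-unsaturated ketone with phosphite reduction of the hydroperoxide; O2 adds to C10 on the face of H-6 because only that approach gives the cis-fused bicycle, the alkene moves to C2=C3, and the ring C8–O bond lies near the nodal plane of the enolate, so β-elimination is not expected.

Step 9
Reactants: 15 7-tert-butyl 1-methyl 7a-hydroxy-3,3-dimethyl-1-(3-methylbut-2-en-1-yl)-5-oxo-1,3,3a,4,5,7a-hexahydro-2-benzofuran-1,7-dicarboxylate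
Product: 16 the 7a-O-triethylsilyl ether of 15
Conditions: TESOTf, 2,6-lutidine, CH2Cl2, −40 → 0 °C
Reagents that add atoms: triethylsilyl trifluoromethanesulfonate, CC[Si](CC)(CC)OS(=O)(=O)C(F)(F)F
Why: Silyl triflate silylation of a hindered tertiary alcohol; the ether blocks retro-aldol cleavage once C9 becomes an aldehyde and later a ketone.

Step 10
Reactants: 16 the 7a-O-triethylsilyl ether of 15
Product: 17 7-tert-butyl 1-methyl 5-hydroxy-3,3-dimethyl-1-(3-methylbut-2-en-1-yl)-7a-(triethylsilyloxy)-1,3,3a,4,5,7a-hexahydro-2-benzofuran-1,7-dicarboxylate (both C5 epimers)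
Conditions: NaBH4, CeCl3·7H2O, MeOH, −40 °C
Reagents that add atoms: none
Why: Luche reduction gives clean 1,2-reduction of the enone and leaves both esters; the new carbinol centre is removed again in step 12.

Step 11
Reactants: 17 7-tert-butyl 1-methyl 5-hydroxy-3,3-dimethyl-1-(3-methylbut-2-en-1-yl)-7a-(triethylsilyloxy)-1,3,3a,4,5,7a-hexahydro-2-benzofuran-1,7-dicarboxylate
Product: 18 tert-butyl 5-hydroxy-1-(hydroxymethyl)-3,3-dimethyl-1-(3-methylbut-2-en-1-yl)-7a-(triethylsilyloxy)-1,3,3a,4,5,7a-hexahydro-2-benzofuran-7-carboxylate
Conditions: LiBH4, THF, MeOH (1 equiv), 0 → 40 °C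
Reagents that add atoms: none
Why: LiBH4 reduces the α-alkoxy methyl ester but not the hindered conjugated tert-butyl ester, which is also too bulky to lactonise with the new primary alcohol.

Step 12
Reactants: 18 tert-butyl 5-hydroxy-1-(hydroxymethyl)-3,3-dimethyl-1-(3-methylbut-2-en-1-yl)-7a-(triethylsilyloxy)-1,3,3a,4,5,7a-hexahydro-2-benzofuran-7-carboxylate
Product: 19 tert-butyl 1-formyl-3,3-dimethyl-1-(3-methylbut-2-en-1-yl)-5-oxo-7a-(triethylsilyloxy)-1,3,3a,4,5,7a-hexahydro-2-benzofuran-7-carboxylate (formyl cis to C4H2 and to the enoate carbon, trans to the silyloxy group)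
Conditions: Dess–Martin periodinane (3 equiv), CH2Cl2, rt
Reagents that add atoms: none
Why: Dess–Martin oxidation converts the allylic alcohol to the enone and the neopentylic alcohol to the aldehyde in one operation; the aldehyde has no α-hydrogen and cannot epimerise.

Step 13
Reactants: 19 tert-butyl 1-formyl-3,3-dimethyl-1-(3-methylbut-2-en-1-yl)-5-oxo-7a-(triethylsilyloxy)-1,3,3a,4,5,7a-hexahydro-2-benzofuran-7-carboxylate
Product: 20 cage ketol tert-butyl ester (bicyclo[2.2.2]oct-2-ene with CO2tBu on C2, bridgehead OH on C4, ketone C9, prenyl on C8, OSiEt3 on bridgehead C10, and the C6–C7Me2–O–C8 tetrahydrofuran)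
Conditions: 2-(pentafluorophenyl)-6,7-dihydro-5H-pyrrolo[2,1-c][1,2,4]triazolium tetrafluoroborate (20 mol%), Et3N (20 mol%), THF, 40 °C
Reagents that add atoms: none
Why: The carbene from the triazolium salt adds to the neopentylic, α-alkoxy aldehyde, proton transfer gives the Breslow enaminol, and this acyl-anion equivalent attacks the ring ketone C4 before the carbene leaves. The closest known reaction type is the carbene-catalysed intramolecular crossed aldehyde–ketone benzoin that gives cyclic tertiary α-ketols. The ring that closes is C4–C5–C6–C10–C8–C9, by a 6-exo-trig attack on the carbonyl carbon, and with it the bicyclo[2.2.2]octenone is complete. The new stereocentre C4 is controlled by the bridge: the aldehyde carbon and C5 lie on the same face of the tetrahydrofuran, so only one face of the ketone can be reached. The step needs 1,2-addition to win over Stetter addition; attack at C3 would be a 5-endo-trig closure and attack at C2 would make a four-membered ring, so ring size secures it. The aldehyde cannot enolise and the C10 oxygen is silylated, which shuts off aldol and retro-aldol paths at C8–C10. A weak amine base is used so that enolisation at C5 stays minor; its aldol onto the aldehyde would give a strained bicyclo[2.2.1] adduct and is reversible, whereas the ketol is the less strained product.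

Step 14
Reactants: 20 cage ketol tert-butyl ester
Product: 22 cage ketol carboxylic acid (as 20 with CO2H on C2; OSiEt3 on C10 retained), via bis(trimethylsilyl) derivative 21 (not isolated)
Conditions: TMSOTf (3 equiv), 2,6-lutidine (4 equiv), CH2Cl2, 0 °C; then citric acid (aq), THF, 0 °C
Reagents that add atoms: none
Why: Silyl triflate-mediated cleavage of a tert-butyl ester through the silyl ester avoids hydroxide; the transient trimethylsilyl ether at C4 and the silyl ester fall off on mild acidic work-up, while the hindered triethylsilyl ether stays.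

Step 15
Reactants: 23 phloroglucinol; 24 3-methylbut-2-enal
Product: 25 2,2-dimethyl-2H-chromene-5,7-diol
Conditions: pyridine, 110 °C (23 in excess)
Reagents that add atoms: none
Why: Chromene annulation of a phenol with an enal (condensation at the ring carbon, then 6π oxa-electrocyclisation); the symmetry of 23 allows one mono-adduct only.

Step 16
Reactants: 25 2,2-dimethyl-2H-chromene-5,7-diol
Product: 26 7-hydroxy-2,2-dimethyl-2H-chromene-5,8-dione
Conditions: (KSO3)2NO (2.2 equiv), KH2PO4 buffer, acetone/H2O, 0 °C → rt
Reagents that add atoms: potassium nitrosodisulfonate, [O]N(S(=O)(=O)[O-])S(=O)(=O)[O-].[K+].[K+]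
Why: Teuber oxidation of a phenol with a free para position; only C8 is para to a hydroxyl (C5–OH) and unsubstituted, so the 5,8-quinone with the C7 hydroxyl retained should result.

Step 17
Reactants: 26 7-hydroxy-2,2-dimethyl-2H-chromene-5,8-dione; 6 prenyl bromide
Product: 27 7-hydroxy-2,2-dimethyl-6-(3-methylbut-2-en-1-yl)-2H-chromene-5,8-dione
Conditions: LiH, DMSO, rt; 6, LiI (cat.), rt
Reagents that add atoms: none
Why: C-alkylation of the lithium salt of a 2-hydroxy-1,4-quinone at its only free ring carbon, the reaction type used to prenylate hydroxynaphthoquinones; the lithium counter-ion in DMSO favours carbon over oxygen.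

Step 18
Reactants: 22 cage ketol carboxylic acid; 27 7-hydroxy-2,2-dimethyl-6-(3-methylbut-2-en-1-yl)-2H-chromene-5,8-dione
Product: 29 2,2-dimethyl-6-(3-methylbut-2-en-1-yl)-5,8-dioxo-5,8-dihydro-2H-chromen-7-yl ester of acid 22, via acid chloride 28 (not isolated)
Conditions: 1-chloro-N,N,2-trimethylprop-1-en-1-amine, CH2Cl2, 0 °C; then 27, Et3N, 0 °C → rt
Reagents that add atoms: none
Why: Neutral acid chloride formation, then O-acylation of the acidic hydroxyquinone; its carbon terminus is blocked by prenyl, the bridgehead C4 hydroxyl is too hindered to acylate, and Bredt strain excludes lactonisation onto it.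

Step 19
Reactants: 29 quinone ester
Product: 31 CNP0222516.1, via C10-hydroxy quinone ester 30 (not isolated)
Conditions: HF (48% aq), MeCN, 0 °C → rt
Reagents that add atoms: none
Why: Fluoride desilylation frees the C10 hydroxyl, which adds to the acyloxy-bearing quinone carbon C6′ through a six-membered transition state (intramolecular oxa-Michael addition under acid catalysis); ketonisation at C1′ then locks the acylal, and reversibility of addition and of enolisation should let C6′ and C1′ settle in the more stable arrangement.

## Compound list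

1 | methyl acetoacetate | COC(=O)CC(C)=O | starting material
2 | acetone | CC(C)=O | starting material
3 | methyl 5-hydroxy-5-methyl-3-oxohexanoate | COC(=O)CC(=O)CC(C)(C)O | intermediate
4 | methyl 2-diazo-5-hydroxy-5-methyl-3-oxohexanoate | COC(=O)C(=[N+]=[N-])C(=O)CC(C)(C)O | intermediate
5 | methyl 5,5-dimethyl-3-oxotetrahydrofuran-2-carboxylate (racemic) | COC(=O)C1OC(C)(C)CC1=O | intermediate
6 | prenyl bromide | CC(C)=CCBr | starting material
7 | methyl (2R)-5,5-dimethyl-2-(3-methylbut-2-en-1-yl)-3-oxotetrahydrofuran-2-carboxylate | CC1(C)O[C@@](CC=C(C)C)(C(=O)OC)C(=O)C1 | intermediate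
8 | 3-bromo-2-methoxyprop-1-ene | COC(=C)CBr | starting material
9 | methyl (2R,4S)-4-(2-methoxyprop-2-en-1-yl)-5,5-dimethyl-2-(3-methylbut-2-en-1-yl)-3-oxotetrahydrofuran-2-carboxylate | COC(=C)C[C@H]1C(C)(C)O[C@@](CC=C(C)C)(C(=O)OC)C1=O | intermediate
10 | methyl (2R,4S)-4-(3-bromo-2-oxopropyl)-5,5-dimethyl-2-(3-methylbut-2-en-1-yl)-3-oxotetrahydrofuran-2-carboxylate | BrCC(=O)C[C@H]1C(C)(C)O[C@@](CC=C(C)C)(C(=O)OC)C1=O | intermediate
11 | tert-butyl 2-(diethoxyphosphoryl)acetate | CCOP(=O)(CC(=O)OC(C)(C)C)OCC | starting material
12 | keto phosphonate (tert-butyl 2-(diethoxyphosphoryl)-4-oxopentanoate carrying the furanone of 10 at C5) | CCOP(=O)(OCC)C(CC(=O)C[C@H]1C(C)(C)O[C@@](CC=C(C)C)(C(=O)OC)C1=O)C(=O)OC(C)(C)C | intermediate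
13 | bicyclic keto diester with C7=C7a alkene | CC(C)(C)OC(=O)C1=C2[C@@H](CC(=O)C1)C(C)(C)O[C@@]2(CC=C(C)C)C(=O)OC | intermediate
14 | tertiary hydroperoxide of 15 | CC(C)(C)OC(=O)C1=CC(=O)C[C@H]2C(C)(C)O[C@@](CC=C(C)C)(C(=O)OC)[C@@]12OO | intermediate
15 | cis-fused γ-hydroxy enone diester | CC(C)(C)OC(=O)C1=CC(=O)C[C@H]2C(C)(C)O[C@@](CC=C(C)C)(C(=O)OC)[C@@]12O | intermediate
16 | triethylsilyl ether of 15 | CC(C)(C)OC(=O)C1=CC(=O)C[C@H]2C(C)(C)O[C@@](CC=C(C)C)(C(=O)OC)[C@@]12O[Si](CC)(CC)CC | intermediate
17 | allylic alcohol (C5 epimers) | CC(C)(C)OC(=O)C1=CC(O)C[C@H]2C(C)(C)O[C@@](CC=C(C)C)(C(=O)OC)[C@@]12O[Si](CC)(CC)CC | intermediate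
18 | diol | CC(C)(C)OC(=O)C1=CC(O)C[C@H]2C(C)(C)O[C@@](CC=C(C)C)(CO)[C@@]12O[Si](CC)(CC)CC | intermediate
19 | keto aldehyde (key-step precursor) | CC(C)(C)OC(=O)C1=CC(=O)C[C@H]2C(C)(C)O[C@@](CC=C(C)C)(C=O)[C@@]12O[Si](CC)(CC)CC | intermediate
20 | cage ketol tert-butyl ester (key-step product) | CC(C)(C)OC(=O)C1=C[C@]3(O)C[C@H]4C(C)(C)O[C@@](CC=C(C)C)(C3=O)[C@@]14O[Si](CC)(CC)CC | intermediate
21 | trimethylsilyl ester, C4 trimethylsilyl ether of 22 | C[Si](C)(C)OC(=O)C1=C[C@]3(O[Si](C)(C)C)C[C@H]4C(C)(C)O[C@@](CC=C(C)C)(C3=O)[C@@]14O[Si](CC)(CC)CC | intermediate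
22 | cage ketol carboxylic acid | OC(=O)C1=C[C@]3(O)C[C@H]4C(C)(C)O[C@@](CC=C(C)C)(C3=O)[C@@]14O[Si](CC)(CC)CC | intermediate
23 | phloroglucinol | Oc1cc(O)cc(O)c1 | starting material
24 | 3-methylbut-2-enal | CC(C)=CC=O | starting material
25 | 2,2-dimethyl-2H-chromene-5,7-diol | CC1(C)C=Cc2c(O)cc(O)cc2O1 | intermediate
26 | 7-hydroxy-2,2-dimethyl-2H-chromene-5,8-dione | O=C1C=C(O)C(=O)C2=C1C=CC(C)(C)O2 | intermediate
27 | 7-hydroxy-2,2-dimethyl-6-(3-methylbut-2-en-1-yl)-2H-chromene-5,8-dione | O=C1C(CC=C(C)C)=C(O)C(=O)C2=C1C=CC(C)(C)O2 | intermediate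
28 | acid chloride of 22 | ClC(=O)C1=C[C@]3(O)C[C@H]4C(C)(C)O[C@@](CC=C(C)C)(C3=O)[C@@]14O[Si](CC)(CC)CC | intermediate
29 | quinone ester (silyl ether) | O=C1C(CC=C(C)C)=C(OC(=O)C3=C[C@]4(O)C[C@H]5C(C)(C)O[C@@](CC=C(C)C)(C4=O)[C@@]35O[Si](CC)(CC)CC)C(=O)C2=C1C=CC(C)(C)O2 | intermediate
30 | quinone ester with free C10 hydroxyl | O=C1C(CC=C(C)C)=C(OC(=O)C3=C[C@]4(O)C[C@H]5C(C)(C)O[C@@](CC=C(C)C)(C4=O)[C@@]35O)C(=O)C2=C1C=CC(C)(C)O2 | intermediate
31 | CNP0222516.1 | CC(C)=CC[C@H]1C(=O)C2=C(OC(C)(C)C=C2)C(=O)[C@@]12OC(=O)C1=C[C@]3(O)C[C@H]4C(C)(C)O[C@@](CC=C(C)C)(C3=O)[C@@]14O2 | target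

## Step count and least certain steps

Total: 19 steps. Longest linear sequence: 16 steps (steps 1–14, 18, 19); steps 15–17 make the ring A fragment.

**Step 13 (key step).** Most likely failure: slow carbene addition to the neopentylic aldehyde, so that reversible enolate aldol at C5 and decomposition of the free carbene take over, or the ketol reverts by retro-benzoin on long heating. Fallback: from 19, reductive carbonyl coupling with SmI2 (THF, −78 °C) joins C4 and C9 as the cis-diol F1; oxidation of its secondary C9 carbinol (Dess–Martin) returns to 20.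

**Step 5.** Most likely failure: poor facial selectivity, because the only bias is the 1,3-related quaternary C8 with two groups of similar size; O-alkylation is a lesser risk. Fallback: reverse the order of the two alkylations. From 5, the dianion (NaH, then n-BuLi) is alkylated at C4 with 8 to give the racemic keto ester F2. Phase-transfer prenylation with 6 under the step 4 catalyst, as the pseudoenantiomer that leads to 9, then brings the prenyl group in anti to a side chain that competes only with hydrogen, and the catalyst selects the matching enantiomer. The route is rejoined at 9, at the cost of a kinetic resolution.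

**Step 7.** Most likely failure: the olefination stalls at the hindered ring ketone, or enolisation of the bromo ketone by the phosphonate anion leads to intramolecular aldol and epoxide formation. Fallback: form the C10–C2 bond by cross-coupling. From 7, KN(SiMe3)2 and PhNTf2 give the enol triflate F3. Me6Sn2 with Pd(PPh3)4 and LiCl gives the vinylstannane F4. Stille acylation with tert-butyl chlorooxoacetate gives the unsaturated keto ester F5. Mukaiyama–Michael addition of 2-(trimethylsilyloxy)propene (TiCl4) and acid-catalysed aldol condensation give the conjugated enone F6, the tautomer of 13. F6 enters step 8 and rejoins the route at 15.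

**Step 8.** Most likely failure: oxygenation at C3 and not at C10, over-oxidation of the dione system, or opening of the tetrahydrofuran from the extended enolate. Fallback: from 13, α-selenenylation (LiN(SiMe3)2, PhSeCl) gives the allylic selenide F7. Oxidation with H2O2/pyridine and [2,3]-sigmatropic shift of the selenoxide deliver oxygen to C10 with the alkene moving to C2=C3, returning to 15.

**Step 19.** Most likely failure: the tertiary hydroxyl adds too slowly and the activated ester hydrolyses, or the adduct collapses by loss of the carboxylate; selectivity at the spiro centre may also be poor. Fallback: reverse the order of the two C–O bonds. From 20, desilylation (HF, MeCN) gives the diol ester F8. Addition–elimination of its C10 hydroxyl (Cs2CO3, kept cold against retro-aldol) on the 7-chloroquinone F9, made from 27 with oxalyl chloride and DMF, gives the quinone ether F10. Cleavage of the tert-butyl ester as in step 14 gives the acid F11. Acid-catalysed conjugate addition of the carboxyl group to the alkoxy-bearing quinone carbon and ketonisation then lead to 31.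

## Further compounds

F1 | step 13 | cage cis-diol tert-butyl ester (C9 carbinol) | CC(C)(C)OC(=O)C1=C[C@]3(O)C[C@H]4C(C)(C)O[C@@](CC=C(C)C)(C3O)[C@@]14O[Si](CC)(CC)CC
F2 | step 5 | methyl 4-(2-methoxyprop-2-en-1-yl)-5,5-dimethyl-3-oxotetrahydrofuran-2-carboxylate (racemic) | COC(=C)CC1C(=O)C(C(=O)OC)OC1(C)C
F3 | step 7 | enol triflate of 7 | CC1(C)O[C@@](CC=C(C)C)(C(=O)OC)C(OS(=O)(=O)C(F)(F)F)=C1
F4 | step 7 | vinyl trimethylstannane | CC1(C)O[C@@](CC=C(C)C)(C(=O)OC)C([Sn](C)(C)C)=C1
F5 | step 7 | dihydrofuranyl keto ester | CC1(C)O[C@@](CC=C(C)C)(C(=O)OC)C(C(=O)C(=O)OC(C)(C)C)=C1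
F6 | step 7 | conjugated enone tautomer of 13 | CC(C)(C)OC(=O)C1=CC(=O)C[C@H]2C(C)(C)O[C@@](CC=C(C)C)(C(=O)OC)C12
F7 | step 8 | α-phenylselenyl ketone of 13 | CC(C)(C)OC(=O)C1=C2[C@@H](CC(=O)C1[Se]c1ccccc1)C(C)(C)O[C@@]2(CC=C(C)C)C(=O)OC
F8 | step 19 | cage ketol tert-butyl ester with free C10 hydroxyl | CC(C)(C)OC(=O)C1=C[C@]3(O)C[C@H]4C(C)(C)O[C@@](CC=C(C)C)(C3=O)[C@@]14O
F9 | step 19 | 7-chloro-2,2-dimethyl-6-(3-methylbut-2-en-1-yl)-2H-chromene-5,8-dione | O=C1C(CC=C(C)C)=C(Cl)C(=O)C2=C1C=CC(C)(C)O2
F10 | step 19 | quinone ether tert-butyl ester | CC(C)(C)OC(=O)C1=C[C@]3(O)C[C@H]4C(C)(C)O[C@@](CC=C(C)C)(C3=O)[C@@]14OC5=C(CC=C(C)C)C(=O)C6=C(OC(C)(C)C=C6)C5=O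
F11 | step 19 | quinone ether carboxylic acid | OC(=O)C1=C[C@]3(O)C[C@H]4C(C)(C)O[C@@](CC=C(C)C)(C3=O)[C@@]14OC5=C(CC=C(C)C)C(=O)C6=C(OC(C)(C)C=C6)C5=O
A1 | alternative 1 | bridged ether dione | C1C[C@H]2C(C)(C)O[C@@](CC=C(C)C)(C1=O)C2=O
A2 | alternative 1 | 2-diazo-4-[2-(2-methylbut-3-en-2-yloxy)propan-2-yl]cyclohexane-1,3-dione | C=CC(C)(C)OC(C)(C)[C@@H]1CCC(=O)C(=[N+]=[N-])C1=O
A3 | alternative 2 | trimethylsilyl ether of the target | CC(C)=CC[C@H]1C(=O)C2=C(OC(C)(C)C=C2)C(=O)[C@@]12OC(=O)C1=C[C@]3(O[Si](C)(C)C)C[C@H]4C(C)(C)O[C@@](CC=C(C)C)(C3=O)[C@@]14O2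
A4 | alternative 2 | acetal diketone | CC(C)=CCCC(=O)C1=C(OC(C)(C)C=C1)C(=O)C2OC(=O)C3=C[C@]4(O[Si](C)(C)C)C[C@H]5C(C)(C)O[C@@](CC=C(C)C)(C4=O)[C@@]35O2
A5 | alternative 3 | cage diol methyl ester | COC(=O)C1=C[C@]3(O)C[C@H]4C(C)(C)O[C@@](CC=C(C)C)(C3=O)[C@@]14O
A6 | alternative 3 | dearomatised diprenyl benzoate | COC(=O)C1=C[C@](O)(CC=C(C)C)C(=O)[C@@](O)(CC=C(C)C)C1=O
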